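**Two branches.** The 5 questions below ask about one share on 4 flasks, and I reckon it by following one substrate molecule.

| setting | grey | green | Friday's | Saturday's | Sunday's | Wednesday's |
|---|---|---|---|---|---|---|
| substrate | 27 mM | 42 mM | 19 mM | 19 mM | 19 mM | 19 mM |
| reagent | 2.5 equiv | 2.5 equiv | 2.50 equiv | 2.50 equiv | 2.50 equiv | 2.50 equiv |
| temperature | 32 °C | 60 °C | 20 °C | 70 °C | 45 °C |  |
| remark | run made earlier | run made earlier |  |  |  | at 70 °C until 80 min, from then on at 20 °C |
| time |  |  | 4.0 h | 4.0 h | 4.0 h | 4.0 h |

- grey (time / h: target / %, side product A / %): 0.200: 17, 0; 0.500: 39, 0; 0.833: 53, 0; 1.33: 66, 1; 2.00: 73, 4; 3.00: 77, 6
- green (time / min: target / %, side product A / %): 6.00: 71, 3; 12.0: 75, 2; 20.0: 75, 9; 25.0: 74, 7; 30.0: 67, 8; 40.0: 68, 10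

(readings scatter by 2 percentage points)

- percent here means substrate units held: one side product A counts as two
- the numbers in the tables scatter by 2 percentage points (one standard deviation)

- the best flask by share of target in all that became target or side product A or side product B; "all alike" if 1.5 percentage points covers them all (Friday's / Saturday's / Sunday's / Wednesday's / all alike)
- share of target in all that became target or side product A or side product B, Friday's
- share of target in all that became target or side product A or side product B, Saturday's
- share of target in all that became target or side product A or side product B, Sunday's
- share of target in all that became target or side product A or side product B, Wednesday's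

**The rule.** A substrate molecule that reacts meets a first branch, where it is lost to side product B or gets through, and a second, where target moves on to side product A or stays, as the late appearance of side product A in the grey run suggests. The asked share is the chance at the first branch times the chance at the second. I call the first chance the keep (the selectivity at that branch). Side product B is not read, so I book the missing rest as side product B, and the last green reading gives a keep of 78.0%, a low figure if substrate remains. The last grey reading gives 83.0%.

**Two extremes.** If target stays for good, the share equals the keep; if target moves on entirely, the share is nothing. A real flask lies between, at keep times second chance, and under my booking those products are the target readings themselves, 77% in the grey run and 68% in the green run.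

**My reckoning.** I put Friday's first, near 83.0%, and Sunday's between those two products. Saturday's comes last and well under 68%, since it is hotter than the green run and read later. Wednesday's stands above Saturday's.

**The forecast.** Working from “selectivity falling as temperature rises”, it names Friday's, with 87%, 48%, 69% (range 62% to 76%) and 61% in the order asked. Its Friday's figure is higher than mine.

**The flask.** The best is Friday's, with 83.6%, 45.1%, 77.9% and 61.1%, so Sunday's lies above the forecast's range and slightly above my upper mark.

    substrate + target → side product A (k = 0.500 M⁻¹ min⁻¹, Ea = 59.0 kJ mol⁻¹)
    substrate + by-product → side product B (k = 1.90 M⁻¹ min⁻¹, Ea = 48.0 kJ mol⁻¹)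
    substrate + reagent ⇌ target + by-product (K = 1.40, k = 7.20 M⁻¹ min⁻¹, Ea = 75.0 kJ mol⁻¹, ΔH = −53.0 kJ mol⁻¹)
    (constants at 70 °C)

**What follows.** In Saturday's at 4.00 h, the forward rate of substrate with reagent alone is 33 times the loss to side product B. In Saturday's, that step alone relaxes, both ways together, with a half-life of 2.06 min, short against 4.0 h. The product of the keep 78.0% and Saturday's second chance 67.0% is 52.3%, above the actual 45.1%, and Saturday's own keep is 67.2%. For the same flask as Saturday's but with 10.0 equiv of reagent, the product of the keep from the green run and that neighbour's second chance is 64.5%; the computed share there is 64.1%.

The runs are calculated for an exercise; the scatter is artificial.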